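The 2,2-dimethyl-4-arylchroman is disconnected at O1–C2 and C4–C4a. The step exploits that C4a of chroman ring B lies between two oxygens (O1 and the C5 hydroxyl, a resorcinol carbon) and that C4 is an allylic benzylic carbon para to the chromene oxygen of ring A. One chiral Brønsted acid unites a racemic 1-aryl-3-methylbut-2-en-1-ol with a resorcylate: stereoconvergent ionisation, enantioselective Friedel–Crafts attack, then hydroalkoxylation closes the pyran. A temporary CO2Me on C6 of ring B (absent from the target) blocks that carbon and chelates the C5 hydroxyl; both prenyl groups travel as allyl groups and are unmasked by cross-metathesis. Both partners derive from one dibromide.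

Key step: step 11

Remark: partly converted species in steps that repeat one reaction at several sites (steps 1, 2, 5, 7, 10, 12, 13) are not numbered; 12 is carried as the racemate because step 11 is stereoconvergent; the catalyst enantiomer in step 11 is assigned by screening; TBS = tert-butyldimethylsilyl, MOM = methoxymethyl.

Step 1
Reactants: 1 dihydroresveratrol (5-[2-(4-hydroxyphenyl)ethyl]benzene-1,3-diol; commercial)
Product: 2 1,3-bis(methoxymethoxy)-5-{2-[4-(methoxymethoxy)phenyl]ethyl}benzene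
Conditions: MOMCl, i-Pr2NEt, CH2Cl2, 0 °C to rt
Reagents that add atoms: chloromethyl methyl ether COCCl
Why: Williamson-type O-alkylation of all three phenols should give ethers that tolerate NBS and organometallic reagents and leave with mild acid.

Step 2
Reactants: 2 1,3-bis(methoxymethoxy)-5-{2-[4-(methoxymethoxy)phenyl]ethyl}benzene
Product: 3 2,4-dibromo-1,5-bis(methoxymethoxy)-3-{2-[4-(methoxymethoxy)phenyl]ethyl}benzene
Conditions: NBS (2.05 equiv), MeCN, 0 °C to rt
Reagents that add atoms: N-bromosuccinimide O=C1CCC(=O)N1Br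
Why: electrophilic aromatic bromination should go para to each OMOM group of the dialkoxy ring, i.e. at the two equivalent carbons flanking the ethylene chain, before the carbon between the two ethers or the mono-alkoxy ring reacts.

Step 3
Reactants: 3 2,4-dibromo-1,5-bis(methoxymethoxy)-3-{2-[4-(methoxymethoxy)phenyl]ethyl}benzene
Product: 5 2-allyl-4-bromo-1,5-bis(methoxymethoxy)-3-{2-[4-(methoxymethoxy)phenyl]ethyl}benzene, via monolithiated bromoarene 4 (not isolated)
Conditions: n-BuLi (1.05 equiv), THF, −78 °C; CuBr·SMe2 (10 mol%), allyl bromide, −78 to 0 °C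
Reagents that add atoms: allyl bromide C=CCBr
Why: bromine–lithium exchange of one of two equivalent bromides (a second exchange on the aryllithium is disfavoured) and copper-catalysed allylation should install the allyl group, a prenyl surrogate that cannot cyclise onto the neighbouring phenol under acid.

Step 4
Reactants: 5 2-allyl-4-bromo-1,5-bis(methoxymethoxy)-3-{2-[4-(methoxymethoxy)phenyl]ethyl}benzene
Product: 7 3-allyl-4,6-bis(methoxymethoxy)-2-{2-[4-(methoxymethoxy)phenyl]ethyl}benzaldehyde, via aryllithium 6 (not isolated)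
Conditions: n-BuLi (1.1 equiv), THF, −78 °C; DMF; H2O
Reagents that add atoms: N,N-dimethylformamide CN(C)C=O
Why: a second bromine–lithium exchange followed by Bouveault formylation should place the aldehyde on the remaining carbon next to the chain.

Step 5
Reactants: 7 3-allyl-4,6-bis(methoxymethoxy)-2-{2-[4-(methoxymethoxy)phenyl]ethyl}benzaldehyde
Product: 8 3-allyl-4,6-dihydroxy-2-[2-(4-hydroxyphenyl)ethyl]benzaldehyde
Conditions: conc. HCl (cat.), MeOH, 45 °C; aqueous work-up
Reagents that add atoms: none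
Why: acid-catalysed acetal exchange with methanol should remove all three MOM groups while the allyl group stays inert.

Step 6
Reactants: 8 3-allyl-4,6-dihydroxy-2-[2-(4-hydroxyphenyl)ethyl]benzaldehyde
Product: 10 8-allyl-5-hydroxy-7-[2-(4-hydroxyphenyl)ethyl]-2,2-dimethyl-2H-chromene-6-carbaldehyde, via vinyl ortho-quinone methide 9 (not isolated)
Conditions: 3-methylbut-2-enal, ethylenediammonium diacetate (20 mol%), toluene, 110 °C (sealed)
Reagents that add atoms: 3-methylbut-2-enal CC(C)=CC=O
Why: Knoevenagel-type condensation at C5 (the only free carbon of the resorcinol ring) and oxa-6π electrocyclisation should close the 2,2-dimethylchromene through the 4-OH para to the aldehyde, because the 6-OH stays hydrogen-bonded to the CHO.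

Step 7
Reactants: 10 8-allyl-5-hydroxy-7-[2-(4-hydroxyphenyl)ethyl]-2,2-dimethyl-2H-chromene-6-carbaldehyde
Product: 11 8-allyl-5-(TBSO)-7-{2-[4-(TBSO)phenyl]ethyl}-2,2-dimethyl-2H-chromene-6-carbaldehyde
Conditions: TBSOTf (2.4 equiv), 2,6-lutidine, CH2Cl2, 0 °C to rt
Reagents that add atoms: tert-butyldimethylsilyl trifluoromethanesulfonate CC(C)(C)[Si](C)(C)OS(=O)(=O)C(F)(F)F
Why: silylation with the reactive triflate should cap both the chelated hindered phenol and the remote phenol with groups that do not participate in cation chemistry and leave with base at the end.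

Step 8
Reactants: 11 8-allyl-5-(TBSO)-7-{2-[4-(TBSO)phenyl]ethyl}-2,2-dimethyl-2H-chromene-6-carbaldehyde
Product: 12 racemic 1-{8-allyl-5-(TBSO)-7-[2-(4-TBSO-phenyl)ethyl]-2,2-dimethyl-2H-chromen-6-yl}-3-methylbut-2-en-1-ol
Conditions: 2-methylprop-1-enylmagnesium bromide, THF, −78 to −30 °C; pH 7 buffer; Et3N-deactivated silica
Reagents that add atoms: 2-methylprop-1-enylmagnesium bromide CC(C)=C[Mg]Br
Why: Grignard 1,2-addition to the aldehyde should give the allylic alcohol as a racemate, which suffices because the next step passes through a planar cation.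

Step 9
Reactants: 5 2-allyl-4-bromo-1,5-bis(methoxymethoxy)-3-{2-[4-(methoxymethoxy)phenyl]ethyl}benzene
Product: 14 methyl 3-allyl-4,6-bis(methoxymethoxy)-2-{2-[4-(methoxymethoxy)phenyl]ethyl}benzoate, via arylmagnesium bromide 13 (not isolated)
Conditions: Mg turnings (activated with 1 mol% DIBAL-H), LiCl, THF, rt to 40 °C; cannulated into ClCO2Me (3 equiv), THF, −40 to 0 °C
Reagents that add atoms: methyl chloroformate COC(=O)Cl
Why: LiCl-assisted magnesium insertion into the aryl bromide (classical Grignard formation, to which MOM ethers and the allyl group are inert) and acylation of the Grignard reagent by inverse addition to excess chloroformate should install the temporary ester, and the two flanking substituents should stop a second addition.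

Step 10
Reactants: 14 methyl 3-allyl-4,6-bis(methoxymethoxy)-2-{2-[4-(methoxymethoxy)phenyl]ethyl}benzoate
Product: 15 methyl 3-allyl-4,6-dihydroxy-2-[2-(4-hydroxyphenyl)ethyl]benzoate
Conditions: conc. HCl (cat.), MeOH, 45 °C
Reagents that add atoms: none
Why: acid-catalysed acetal exchange should free the phenols without touching the hindered chelated ester or the allyl group.

Step 11
Reactants: 12 racemic 1-{8-allyl-5-(TBSO)-7-[2-(4-TBSO-phenyl)ethyl]-2,2-dimethyl-2H-chromen-6-yl}-3-methylbut-2-en-1-ol; 15 methyl 3-allyl-4,6-dihydroxy-2-[2-(4-hydroxyphenyl)ethyl]benzoate (1.2 equiv)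
Product: 18 methyl (4R)-8-allyl-4-{8-allyl-5-(TBSO)-7-[2-(4-TBSO-phenyl)ethyl]-2,2-dimethyl-2H-chromen-6-yl}-5-hydroxy-7-[2-(4-hydroxyphenyl)ethyl]-2,2-dimethylchromane-6-carboxylate, via allyl cation ion pair 16 (not isolated), via Friedel-Crafts adduct 17 (not isolated)
Conditions: chiral 3,3'-diaryl-BINOL N-triflylphosphoramide (10 mol%), 5 Å MS, CH2Cl2, −40 °C, then 35 °C
Reagents that add atoms: none
Why: Proposed new method: the acid ionises both enantiomers of 12 to one planar allyl cation 16 held in a contact ion pair with the chiral anion (stereoconvergent), the anion hydrogen-bonds the free 4-OH of 15, and C5 of 15 (the only unsubstituted carbon of that ring, flanked by both oxygens) attacks the benzylic terminus to give 17. The closest known reaction types are chiral phosphoric acid or phosphoramide catalysed enantioselective SN1-type allylic substitutions and quinone-methide Friedel–Crafts alkylations of phenols, and the achiral acid-mediated chroman annulation of phenols with allylic alcohols; their union on a non-quinoid, tetra-ortho-substituted diarylmethine is new. The pyran ring then closes by Markovnikov protonation of the CH=CMe2 unit of 17 and capture of the tertiary cation by the same phenol oxygen, a cationic 6-endo-trig hydroalkoxylation that creates no further stereocentre. The C4 stereocentre is set in the C–C bond formation by the face of 16 that the chiral anion leaves open, and the catalyst enantiomer is selected for (R). The step needs attack at the benzylic and not the tertiary terminus (the latter would build a quaternary centre next to a di-ortho-substituted ring and its O-alkylation is reversible), ring closure through the 4-OH and not the 6-OH (the 6-OH is locked in a hydrogen bond to the ester, which also occupies the only other nucleophilic carbon), and protonation of the isobutenyl unit in preference to the two allyl groups (secondary cations) and the chromene alkene. The silyl ether on ring A prevents its own oxygen from closing on the cation.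

Step 12
Reactants: 18 methyl (4R)-8-allyl-4-{8-allyl-5-(TBSO)-7-[2-(4-TBSO-phenyl)ethyl]-2,2-dimethyl-2H-chromen-6-yl}-5-hydroxy-7-[2-(4-hydroxyphenyl)ethyl]-2,2-dimethylchromane-6-carboxylate
Product: 19 methyl (4R)-4-{5-(TBSO)-7-[2-(4-TBSO-phenyl)ethyl]-2,2-dimethyl-8-(3-methylbut-2-enyl)-2H-chromen-6-yl}-5-hydroxy-7-[2-(4-hydroxyphenyl)ethyl]-2,2-dimethyl-8-(3-methylbut-2-enyl)chromane-6-carboxylate
Conditions: (H2IMes)(PCy3)Cl2Ru=CHPh (10 mol%), 2-methylbut-2-ene/CH2Cl2, 40 °C (sealed)
Reagents that add atoms: 2-methylbut-2-ene CC=C(C)C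
Why: olefin cross-metathesis with excess 2-methylbut-2-ene should convert both terminal allyl groups into prenyl groups, while the cyclic chromene alkene next to a quaternary carbon should not take part.

Step 13
Reactants: 19 methyl (4R)-4-{5-(TBSO)-7-[2-(4-TBSO-phenyl)ethyl]-2,2-dimethyl-8-(3-methylbut-2-enyl)-2H-chromen-6-yl}-5-hydroxy-7-[2-(4-hydroxyphenyl)ethyl]-2,2-dimethyl-8-(3-methylbut-2-enyl)chromane-6-carboxylate
Product: 21 (4R)-4-{5-hydroxy-7-[2-(4-hydroxyphenyl)ethyl]-2,2-dimethyl-8-(3-methylbut-2-enyl)-2H-chromen-6-yl}-7-[2-(4-hydroxyphenyl)ethyl]-2,2-dimethyl-8-(3-methylbut-2-enyl)chroman-5-ol, via hydroxy acid 20 (not isolated)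
Conditions: NaOH, MeOH/H2O (degassed), reflux; AcOH to pH 5; toluene, 90 °C
Reagents that add atoms: none
Why: hydroxide should cleave both aryl silyl ethers and saponify the ester, and the resulting ortho-hydroxy para-alkoxy benzoic acid should lose CO2 on gentle heating (decarboxylation of a β-resorcylic-type acid), leaving the benzylic stereocentre untouched.

Compound list
1 | dihydroresveratrol | Oc1ccc(CCc2cc(O)cc(O)c2)cc1 | starting material
2 | 1,3-bis(methoxymethoxy)-5-{2-[4-(methoxymethoxy)phenyl]ethyl}benzene | COCOc1ccc(CCc2cc(OCOC)cc(OCOC)c2)cc1 | intermediate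
3 | 2,4-dibromo-1,5-bis(methoxymethoxy)-3-{2-[4-(methoxymethoxy)phenyl]ethyl}benzene | Brc1c(CCc2ccc(OCOC)cc2)c(Br)c(OCOC)cc1OCOC | intermediate
4 | monolithiated bromoarene (one Br of 3 replaced by Li) | [Li]c1c(CCc2ccc(OCOC)cc2)c(Br)c(OCOC)cc1OCOC | intermediate
5 | 2-allyl-4-bromo-1,5-bis(methoxymethoxy)-3-{2-[4-(methoxymethoxy)phenyl]ethyl}benzene | C=CCc1c(CCc2ccc(OCOC)cc2)c(Br)c(OCOC)cc1OCOC | intermediate
6 | aryllithium (Br of 5 replaced by Li) | [Li]c1c(CCc2ccc(OCOC)cc2)c(CC=C)c(OCOC)cc1OCOC | intermediate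
7 | 3-allyl-4,6-bis(methoxymethoxy)-2-{2-[4-(methoxymethoxy)phenyl]ethyl}benzaldehyde | C=CCc1c(CCc2ccc(OCOC)cc2)c(C=O)c(OCOC)cc1OCOC | intermediate
8 | 3-allyl-4,6-dihydroxy-2-[2-(4-hydroxyphenyl)ethyl]benzaldehyde | C=CCc1c(CCc2ccc(O)cc2)c(C=O)c(O)cc1O | intermediate
9 | vinyl ortho-quinone methide (cyclohexadienone with exocyclic 3-methylbut-2-enylidene) | C=CCC1=C(CCc2ccc(O)cc2)C(C=O)=C(O)C(=CC=C(C)C)C1=O | intermediate
10 | 8-allyl-5-hydroxy-7-[2-(4-hydroxyphenyl)ethyl]-2,2-dimethyl-2H-chromene-6-carbaldehyde | C=CCc1c(CCc2ccc(O)cc2)c(C=O)c(O)c2c1OC(C)(C)C=C2 | intermediate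
11 | 8-allyl-5-(TBSO)-7-{2-[4-(TBSO)phenyl]ethyl}-2,2-dimethyl-2H-chromene-6-carbaldehyde | C=CCc1c(CCc2ccc(O[Si](C)(C)C(C)(C)C)cc2)c(C=O)c(O[Si](C)(C)C(C)(C)C)c2c1OC(C)(C)C=C2 | intermediate
12 | racemic 1-{8-allyl-5-(TBSO)-7-[2-(4-TBSO-phenyl)ethyl]-2,2-dimethyl-2H-chromen-6-yl}-3-methylbut-2-en-1-ol | C=CCc1c(CCc2ccc(O[Si](C)(C)C(C)(C)C)cc2)c(C(O)C=C(C)C)c(O[Si](C)(C)C(C)(C)C)c2c1OC(C)(C)C=C2 | intermediate
13 | arylmagnesium bromide (Br of 5 replaced by MgBr) | C=CCc1c(CCc2ccc(OCOC)cc2)c([Mg]Br)c(OCOC)cc1OCOC | intermediate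
14 | methyl 3-allyl-4,6-bis(methoxymethoxy)-2-{2-[4-(methoxymethoxy)phenyl]ethyl}benzoate | C=CCc1c(CCc2ccc(OCOC)cc2)c(C(=O)OC)c(OCOC)cc1OCOC | intermediate
15 | methyl 3-allyl-4,6-dihydroxy-2-[2-(4-hydroxyphenyl)ethyl]benzoate | C=CCc1c(CCc2ccc(O)cc2)c(C(=O)OC)c(O)cc1O | intermediate
16 | 1-(chromen-6-yl)-3-methylbut-2-enyl cation from 12 (ion pair with the chiral anion) | C=CCc1c(CCc2ccc(O[Si](C)(C)C(C)(C)C)cc2)c([CH+]C=C(C)C)c(O[Si](C)(C)C(C)(C)C)c2c1OC(C)(C)C=C2 | intermediate
17 | methyl 3-allyl-5-[(1R)-1-(chromen-6-yl of 12)-3-methylbut-2-enyl]-4,6-dihydroxy-2-[2-(4-hydroxyphenyl)ethyl]benzoate | C=CCc1c(CCc2ccc(O[Si](C)(C)C(C)(C)C)cc2)c([C@H](c2c(O)c(CC=C)c(CCc3ccc(O)cc3)c(C(=O)OC)c2O)C=C(C)C)c(O[Si](C)(C)C(C)(C)C)c2c1OC(C)(C)C=C2 | intermediate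
18 | methyl (4R)-8-allyl-4-{8-allyl-5-(TBSO)-7-[2-(4-TBSO-phenyl)ethyl]-2,2-dimethyl-2H-chromen-6-yl}-5-hydroxy-7-[2-(4-hydroxyphenyl)ethyl]-2,2-dimethylchromane-6-carboxylate | C=CCc1c(CCc2ccc(O[Si](C)(C)C(C)(C)C)cc2)c([C@H]2CC(C)(C)Oc3c(CC=C)c(CCc4ccc(O)cc4)c(C(=O)OC)c(O)c32)c(O[Si](C)(C)C(C)(C)C)c2c1OC(C)(C)C=C2 | intermediate
19 | bis-prenyl analogue of 18 (both allyl groups converted to 3-methylbut-2-enyl) | CC(C)=CCc1c(CCc2ccc(O[Si](C)(C)C(C)(C)C)cc2)c([C@H]2CC(C)(C)Oc3c(CC=C(C)C)c(CCc4ccc(O)cc4)c(C(=O)OC)c(O)c32)c(O[Si](C)(C)C(C)(C)C)c2c1OC(C)(C)C=C2 | intermediate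
20 | (4R)-chromane-6-carboxylic acid of the target skeleton (all phenols free) | CC(C)=CCc1c(CCc2ccc(O)cc2)c([C@H]2CC(C)(C)Oc3c(CC=C(C)C)c(CCc4ccc(O)cc4)c(C(=O)O)c(O)c32)c(O)c2c1OC(C)(C)C=C2 | intermediate
21 | (4R)-4-{5-hydroxy-7-[2-(4-hydroxyphenyl)ethyl]-2,2-dimethyl-8-(3-methylbut-2-enyl)-2H-chromen-6-yl}-7-[2-(4-hydroxyphenyl)ethyl]-2,2-dimethyl-8-(3-methylbut-2-enyl)chroman-5-ol (CNP0103951.1) | CC(C)=CCc1c(CCc2ccc(O)cc2)c([C@H]2CC(C)(C)Oc3c(CC=C(C)C)c(CCc4ccc(O)cc4)cc(O)c32)c(O)c2c1OC(C)(C)C=C2 | target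

Total step count: 13. Longest linear sequence: 11 steps (steps 1–8, then 11–13); steps 9–10 form the second branch from 5.

Steps most likely to fail

Step 11 (Proposed new method). The ion pair may be too loose for good facial selectivity at so congested a diarylmethine. The ortho silyl group may be lost from the cation, after which ring A's own oxygen would close on the diene by electrocyclisation. The cascade may also stall after the C–C bond formation. Fallback with known chemistry, setting out from 12 and 15: condensation with an achiral acid (p-TsOH·H2O cat., CH2Cl2, 0 °C to rt; the established phenol–allylic alcohol chroman annulation) should pass through cation 16 and the racemic adduct F1 to the racemic chroman F2. Preparative chiral SFC would then separate the wanted enantiomer from the (4S)-enantiomer F3, and the route resumes at 18.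

Step 13. Hydroxide attack at the doubly ortho-substituted, chelated ester may be too slow, and prolonged heating of the polyphenolate in base invites air oxidation. Fallback, setting out from 5: the methyl ester is exchanged for a fluoride-labile ester, so that no nucleophile has to reach the hindered carbonyl. The arylmagnesium bromide 13 (made as in step 9) is quenched with 2-(trimethylsilyl)ethyl chloroformate to give the 2-(trimethylsilyl)ethyl ester F4. HCl/MeOH should give the triol ester F5. Under the conditions of step 11 with 12, this should give, via 16 and the adduct F6, the chroman F7. Cross-metathesis as in step 12 should give the bis-prenyl ester F8. TBAF (THF, rt) should then cleave the ester and both silyl ethers, and the liberated acid 20 should decarboxylate on buffering with AcOH and gentle warming, returning to the route at 21.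

Step 8. The ortho silyl group may migrate to the new magnesium alkoxide, after which elimination and electrocyclisation would close a second chromene on ring A; the product may also ionise on acidic silica. Fallback, setting out from 11: Wittig olefination with the ylide from (2-methylallyl)triphenylphosphonium chloride and KOtBu (THF, 0 °C) should give the diene F9 as an E/Z mixture, with no alkoxide next to the silyl ether. Under the acid of step 11 the diene should be protonated at its terminal CH2 to the same cation 16, so that F9 and 15 should give 18 via 17, where the route resumes.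

Further compounds
F1 | step 11 | racemic Friedel–Crafts adduct (racemate of 17; not isolated) | C=CCc1c(CCc2ccc(O[Si](C)(C)C(C)(C)C)cc2)c(C(C=C(C)C)c2c(O)c(CC=C)c(CCc3ccc(O)cc3)c(C(=O)OC)c2O)c(O[Si](C)(C)C(C)(C)C)c2c1OC(C)(C)C=C2
F2 | step 11 | racemic chroman (racemate of 18) | C=CCc1c(CCc2ccc(O[Si](C)(C)C(C)(C)C)cc2)c(C2CC(C)(C)Oc3c(CC=C)c(CCc4ccc(O)cc4)c(C(=O)OC)c(O)c32)c(O[Si](C)(C)C(C)(C)C)c2c1OC(C)(C)C=C2
F3 | step 11 | (4S)-enantiomer of 18 | C=CCc1c(CCc2ccc(O[Si](C)(C)C(C)(C)C)cc2)c([C@@H]2CC(C)(C)Oc3c(CC=C)c(CCc4ccc(O)cc4)c(C(=O)OC)c(O)c32)c(O[Si](C)(C)C(C)(C)C)c2c1OC(C)(C)C=C2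
F4 | step 13 | 2-(trimethylsilyl)ethyl 3-allyl-4,6-bis(methoxymethoxy)-2-{2-[4-(methoxymethoxy)phenyl]ethyl}benzoate | C=CCc1c(CCc2ccc(OCOC)cc2)c(C(=O)OCC[Si](C)(C)C)c(OCOC)cc1OCOC
F5 | step 13 | 2-(trimethylsilyl)ethyl 3-allyl-4,6-dihydroxy-2-[2-(4-hydroxyphenyl)ethyl]benzoate | C=CCc1c(CCc2ccc(O)cc2)c(C(=O)OCC[Si](C)(C)C)c(O)cc1O
F6 | step 13 | 2-(trimethylsilyl)ethyl ester analogue of adduct 17 (not isolated) | C=CCc1c(CCc2ccc(O[Si](C)(C)C(C)(C)C)cc2)c([C@H](c2c(O)c(CC=C)c(CCc3ccc(O)cc3)c(C(=O)OCC[Si](C)(C)C)c2O)C=C(C)C)c(O[Si](C)(C)C(C)(C)C)c2c1OC(C)(C)C=C2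
F7 | step 13 | 2-(trimethylsilyl)ethyl ester analogue of chroman 18 | C=CCc1c(CCc2ccc(O[Si](C)(C)C(C)(C)C)cc2)c([C@H]2CC(C)(C)Oc3c(CC=C)c(CCc4ccc(O)cc4)c(C(=O)OCC[Si](C)(C)C)c(O)c32)c(O[Si](C)(C)C(C)(C)C)c2c1OC(C)(C)C=C2
F8 | step 13 | 2-(trimethylsilyl)ethyl ester analogue of 19 | CC(C)=CCc1c(CCc2ccc(O[Si](C)(C)C(C)(C)C)cc2)c([C@H]2CC(C)(C)Oc3c(CC=C(C)C)c(CCc4ccc(O)cc4)c(C(=O)OCC[Si](C)(C)C)c(O)c32)c(O[Si](C)(C)C(C)(C)C)c2c1OC(C)(C)C=C2
F9 | step 8 | 8-allyl-5-(TBSO)-7-{2-[4-(TBSO)phenyl]ethyl}-2,2-dimethyl-6-(3-methylbuta-1,3-dienyl)-2H-chromene (E/Z mixture) | C=CCc1c(CCc2ccc(O[Si](C)(C)C(C)(C)C)cc2)c(C=CC(C)=C)c(O[Si](C)(C)C(C)(C)C)c2c1OC(C)(C)C=C2
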